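Late in the alder run, in which a single-handed catalyst and a solid reagent turn a racemic pair of substrates into products, the total reacted stopped rising in a straight line. The two substrates together lost 10 percentage points between 20.0 min and 25.0 min, but 7.5 points between 25.0 min and 30.0 min, and each such loss carries a scatter of about 0.6 points.

| setting | larch | alder | flask |
|---|---|---|---|
| left-handed substrate | 0.30 M | 0.30 M | 0.30 M |
| right-handed substrate | 0.30 M | 0.30 M | 0.30 M |
| protic impurity | 0.030 M | 0.030 M | 0.0300 M |
| solid reagent | 0.36 M | 0.36 M | 0.360 M |
| precatalyst | 0.40 mM | 0.90 mM | 0.60 mM |
| remark | run made earlier | run made earlier |  |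
| time |  |  | 30 min |

- larch (time / min: left-handed substrate / %, right-handed substrate / %, left-handed product / %): 2.00: 49.7, 48.7, 0.3; 6.00: 47.9, 44.5, 2.1; 10.0: 46.5, 39.3, 2.9; 15.0: 43.9, 32.8, 6.0; 25.0: 38.8, 19.7, 11.3; 30.0: 34.5, 14.3, 14.6
- alder (time / min: left-handed substrate / %, right-handed substrate / %, left-handed product / %): 5.00: 48.6, 43.5, 1.8; 10.0: 45.7, 36.6, 4.1; 15.0: 43.3, 30.0, 6.9; 20.0: 40.1, 22.6, 10.0; 25.0: 36.9, 15.7, 14.2; 30.0: 33.6, 11.5, 16.3

(standard deviation of a reading: 0.3 percentage points)

- free catalyst is single-handed; left-handed substrate and right-handed substrate are mirror images of each other, charged as a racemate, each of them at the stated concentration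
- as a solid, counted per litre of solution: solid reagent
- at the start none of the solid reagent is in solution
- an excess is below zero if the other one leads

1. part of the left-handed substrate and right-handed substrate charged together that has reacted at 30 min
2. excess of left-handed product over right-handed product in the product at 30 min
3. excess of right-handed substrate over left-handed substrate among what is left of the two at 30 min

My first estimate for the flask was an interpolation in precatalyst. At 30.0 min the larch run had reacted 51.2 % and the alder run 54.9 %, which puts 0.60 mM of precatalyst at 52.7 %. My objection was that 2.25 times the precatalyst gave 1.07 times the total reacted, so a line in precatalyst had little ground.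

I therefore wrote the balance of the solid reagent, the limiting reagent, charged at 0.360 M against 0.600 M of substrates. I assumed that one portion of reagent goes to each product formed and one to each protic impurity. The reagent charge less the impurity charge, over the two substrates together, comes to 55.0 %, and I call this the balance conversion.

The doubt was whether the impurity really takes its full charge, since the sum without it gives 60.0 %. The alder run leaned towards the full charge: its readings bent at 54.9 %, and the scatter of that sum is about 0.42 points. The larch run, at 51.2 %, still lost 9.7 points in its last 5.00 min. So I placed the flask between 52.7 % and 55.0 %.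

The forecast gave c = 53.5 %, eP = −40.2 % and eS = −46.2 %, with the words “Stoichiometry sets a cap”. The flask gave c = 54.5 %, inside my bracket, with eP = −40.1 % and eS = −48.1 %.

    free catalyst + left-handed substrate ⇌ catalyst intermediate A (K = 6.60 M⁻¹, k = 360 M⁻¹ s⁻¹)
    free catalyst + right-handed substrate ⇌ catalyst intermediate B (K = 74.0 M⁻¹, k = 340 M⁻¹ s⁻¹)
    partner + catalyst intermediate A → free catalyst + left-handed product (k = 290 M⁻¹ s⁻¹)
    partner + catalyst intermediate B → free catalyst + right-handed product (k = 99.0 M⁻¹ s⁻¹)
    partner + protic impurity → quenched reagent (k = 0.650 M⁻¹ s⁻¹)
    precatalyst → free catalyst (k = 0.00750 s⁻¹)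
    solid reagent ⇌ partner, rate k7*(cs7 - [partner]) while solid is left; crystals form when [partner] > cs7 (solubility = 21.0 mM, k = 0.0110 s⁻¹)

In the flask at 30.0 min the solid reagent stood at 0.461 % of its charge, and the quenched reagent at 0.0290 M, nearly all of the impurity charge. How the flask's reagent was shared between the two products came mainly from the return of catalyst intermediate A to free catalyst and left-handed substrate: the simulated run without that return gave eP = 76.2 % against −40.1 %. A further flask, the same but with 0.14 M of solid reagent, has a balance conversion of 18.3 %, or 19.5 % once the 24 % of protic impurity left unspent is counted, and it reached 19.6 %.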